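**Retrosynthetic overview**
1. The target ⇒ (hydroquinone release and O-sulfation last) the C12 alcohol; the C15–C1′ bond ⇒ a C15 Grignard reagent of a 12-silyloxy-labd-7-ene plus an (E)-aryl-prenyl chloride made from 1,4-dimethoxybenzene and prenyl bromide.
2. C7=C8 and C12–O ⇒ eliminative C8–O opening of an 8α,12-epoxylabdane, i.e. a tetrahydrofuran (O, C8, C9, C11, C12) fused to ring B.
3. That ether ⇒ 8α-hydroxylabdan-15-yl pivalate by 1,5-hydrogen transfer to a C8 alkoxyl radical. The feature used: the equatorial 8α-oxygen on ring B and the C12 methylene are 1,5-related through C9 and C11, so the chiral-pool oxygen can be moved from C8 to C12.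
4. The precursor ⇒ sclareol, which supplies C1–C15, all five methyl groups, rings A/B and C5, C9, C10. It needs allylic transposition, Ru-BINAP hydrogenation (sets C13) and pivaloylation.
5. Ring order: the A/B decalin is taken from the pool; the tetrahydrofuran is the only ring made (step 6) and is opened again (step 7); the arene is bought.

Key step: step 6

**Remarks and assumptions**
- Labdane numbering (C1–C20) is used for all terpenoid compounds, the target included. The four carbons brought in with the aryl fragment are C1′–C4′ (C1′ bonded to C15, C4′ benzylic).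
- The descriptor at C13 changes from S (compounds 5–7) to R (from 8 on) only because C12 gains priority once it carries a heteroatom. The spatial arrangement is unchanged.
- Assumption: the sulfate monoesters 24–26 are written as free hydrogen sulfates, as in the target SMILES. In the flask they would be handled as sodium salts, and the acid form corresponds to the salt after H+ exchange.

**Route**

Step 1
Reactants: 1 sclareol
Product: 2 sclareol diacetate
Conditions: AcCl, PhNMe2, CH2Cl2, 0 °C → rt
Reagents that add atoms: acetyl chloride CC(=O)Cl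
Why: Exhaustive O-acetylation with an acyl chloride and a weak aniline base should esterify both tertiary alcohols without dehydration and installs the C13 allylic acetate needed for the transposition.

Step 2
Reactants: 2 sclareol diacetate
Product: 3 (13E)-labd-13-ene-8α,15-diyl diacetate
Conditions: PdCl2(MeCN)2 (5 mol%), THF, rt
Reagents that add atoms: none
Why: The Pd(II)-catalysed [3,3] allylic acetate transposition (cyclisation-induced rearrangement) moves the ester from tertiary C13 to primary C15 and the alkene to C13=C14, and the chair-like intermediate with the larger C12 chain equatorial should favour the E isomer.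

Step 3
Reactants: 3 (13E)-labd-13-ene-8α,15-diyl diacetate
Product: 4 (13E)-labd-13-ene-8α,15-diol
Conditions: KOH, MeOH, reflux; recrystallisation (AgNO3–silica if needed) to remove any 13Z isomer
Reagents that add atoms: none
Why: Saponification frees the allylic C15 hydroxyl that must bind ruthenium in step 4, and the crystalline E diol can be purified from the Z isomer, which would otherwise give the C13 epimer.

Step 4
Reactants: 4 (13E)-labd-13-ene-8α,15-diol
Product: 5 (13S)-labdane-8α,15-diol
Conditions: H2 (50 atm), Ru(OAc)2[(R)-BINAP] (1 mol%), MeOH, rt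
Reagents that add atoms: none
Why: Noyori hydrogenation of a γ,γ-disubstituted allylic alcohol; the hydroxyl-bound Ru–(R)-BINAP catalyst should add H2 to the face of the E alkene that gives 13S (the sense of geraniol → (S)-citronellol), under catalyst control and independent of the remote decalin.

Step 5
Reactants: 5 (13S)-labdane-8α,15-diol
Product: 6 (13S)-8α-hydroxylabdan-15-yl pivalate
Conditions: PivCl, pyridine, CH2Cl2, 0 °C
Reagents that add atoms: pivaloyl chloride CC(C)(C)C(=O)Cl
Why: Sterically selective acylation esterifies the primary C15 hydroxyl and leaves the tertiary 8α-hydroxyl free for the key step.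

Step 6
Reactants: 6 (13S)-8α-hydroxylabdan-15-yl pivalate
Product: 9 (12R,13R)-8α,12-epoxylabdan-15-yl pivalate, via C8 hypoiodite 7 (not isolated), via 12-iodo alcohol 8 (not isolated)
Conditions: PhI(OAc)2 (1.5 equiv), I2 (1.0 equiv), cyclohexane, hν (tungsten lamp), 25–40 °C, N2
Reagents that add atoms: none
Why: Acetyl hypoiodite formed from PhI(OAc)2 and I2 converts the tertiary 8α-OH into hypoiodite 7; visible light cleaves its O–I bond, the C8 alkoxyl radical abstracts a C12 hydrogen through the six-membered transition state O–C8–C9–C11–C12–H, the C12 radical is iodinated to 8, and the hydroxyl then displaces the (oxidatively activated) iodide. This is the hypoiodite remote C–H etherification of alcohols, a long-used reaction of steroidal and terpenoid alcohols that carry a δ-methylene. The tetrahydrofuran (O, C8, C9, C11, C12) closes in a 5-exo-tet mode and is trans-fused to ring B as in ambroxide, because the 8α oxygen and the C9 side arm are both equatorial and gauche. C12 is the only new stereocentre and should be decided in the ring-closing transition state, where the C13 branch takes the α face syn to H-9, away from the axial C8 methyl and C10, giving 12R; C13 is not touched. The step needs 1,5-hydrogen transfer to beat β-scission of the C8–C9 bond and 1,6-transfer from the tertiary C13–H: the rigid chair holds only the C12 hydrogens within reach of the equatorial oxygen, and a non-polar solvent at or below 40 °C disfavours fragmentation.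

Step 7
Reactants: 9 (12R,13R)-8α,12-epoxylabdan-15-yl pivalate
Product: 10 (12R,13R)-12-acetoxylabd-7-en-15-yl pivalate
Conditions: Ac2O, BF3·OEt2 (cat.), CH2Cl2, −30 → 0 °C
Reagents that add atoms: acetic anhydride CC(=O)OC(C)=O
Why: Lewis-acid acetolysis of the ether (O-acylation, ionisation of the tertiary C8–O bond, E1 loss of H-7) should give the Zaitsev trisubstituted C7=C8 alkene and traps the C12 oxygen as an acetate so that the ring cannot re-close; the C12–O bond is never broken, so 12R is retained.

Step 8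
Reactants: 10 (12R,13R)-12-acetoxylabd-7-en-15-yl pivalate
Product: 11 (12R,13R)-12-hydroxylabd-7-en-15-yl pivalate
Conditions: K2CO3 (cat.), MeOH, rt
Reagents that add atoms: none
Why: Base-catalysed transesterification should remove the acetate much faster than the tert-butyl-shielded pivalate, freeing only the C12 hydroxyl.

Step 9
Reactants: 11 (12R,13R)-12-hydroxylabd-7-en-15-yl pivalate
Product: 12 (12R,13R)-12-(tert-butyldimethylsilyloxy)labd-7-en-15-yl pivalate
Conditions: TBSOTf, 2,6-lutidine, CH2Cl2, 0 °C
Reagents that add atoms: tert-butyldimethylsilyl triflate CC(C)(C)[Si](C)(C)OS(=O)(=O)C(F)(F)F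
Why: Silylation with the silyl triflate should protect even this hindered secondary alcohol, giving a group that is inert to the organomagnesium chemistry ahead.

Step 10
Reactants: 12 (12R,13R)-12-(tert-butyldimethylsilyloxy)labd-7-en-15-yl pivalate
Product: 13 (12R,13R)-12-(tert-butyldimethylsilyloxy)labd-7-en-15-ol
Conditions: DIBAL-H, CH2Cl2, −78 °C; Rochelle salt work-up
Reagents that add atoms: none
Why: Hydride reduction cleaves the pivalate to the primary alcohol, while the silyl ether and the trisubstituted alkene are inert.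

Step 11
Reactants: 13 (12R,13R)-12-(tert-butyldimethylsilyloxy)labd-7-en-15-ol
Product: 14 (12R,13R)-15-bromo-12-(tert-butyldimethylsilyloxy)labd-7-ene
Conditions: CBr4, PPh3, CH2Cl2, 0 °C
Reagents that add atoms: carbon tetrabromide BrC(Br)(Br)Br
Why: The Appel reaction replaces the primary hydroxyl by bromide in an SN2 step under near-neutral conditions that spare the silyl ether and the alkene.

Step 12
Reactants: 15 1,4-dimethoxybenzene; 16 prenyl bromide
Product: 18 1,4-dimethoxy-2-(3-methylbut-2-en-1-yl)benzene, via 2,5-dimethoxyphenyllithium 17 (not isolated)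
Conditions: n-BuLi, TMEDA, THF, 0 °C; then 16, −78 °C → rt
Reagents that add atoms: none
Why: Methoxy-directed ortho-lithiation followed by SN2 allylation of the aryllithium at the primary carbon of prenyl bromide should give the mono-prenylated arene.

Step 13
Reactants: 18 1,4-dimethoxy-2-(3-methylbut-2-en-1-yl)benzene
Product: 19 (2E)-4-(2,5-dimethoxyphenyl)-2-methylbut-2-en-1-ol
Conditions: SeO2 (cat.), t-BuOOH, CH2Cl2, rt
Reagents that add atoms: selenium dioxide O=[Se]=O; tert-butyl hydroperoxide CC(C)(C)OO
Why: The Sharpless catalytic selenium dioxide allylic oxidation (ene reaction, then [2,3]-sigmatropic shift) oxidises the (E)-methyl at the more substituted alkene terminus and should give the E allylic alcohol; the benzylic CH2 sits at the less substituted terminus and is not attacked.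

Step 14
Reactants: 19 (2E)-4-(2,5-dimethoxyphenyl)-2-methylbut-2-en-1-ol
Product: 20 2-[(2E)-4-chloro-3-methylbut-2-en-1-yl]-1,4-dimethoxybenzene
Conditions: NCS, PPh3, THF, 0 °C → rt
Reagents that add atoms: N-chlorosuccinimide O=C1CCC(=O)N1Cl
Why: Appel-type chlorination through an alkoxyphosphonium ion that chloride displaces at the primary carbon (SN2) should proceed without allylic transposition or loss of the E geometry.

Step 15
Reactants: 14 (12R,13R)-15-bromo-12-(tert-butyldimethylsilyloxy)labd-7-ene; 20 2-[(2E)-4-chloro-3-methylbut-2-en-1-yl]-1,4-dimethoxybenzene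
Product: 22 (12R,13R)-12-(tert-butyldimethylsilyloxy)-15-[(2E)-4-(2,5-dimethoxyphenyl)-2-methylbut-2-en-1-yl]labd-7-ene, via C15 Grignard reagent 21 (not isolated)
Conditions: Mg, THF, 40 °C; then 20, Li2CuCl4 (3 mol%), THF, −20 → 0 °C
Reagents that add atoms: none
Why: Kochi-type Li2CuCl4-catalysed coupling of a primary alkyl Grignard reagent with a primary allylic chloride in THF should be α-selective (SN2) and keep the E alkene, forming the C15–C1′ bond.

Step 16
Reactants: 22 (12R,13R)-12-(tert-butyldimethylsilyloxy)-15-[(2E)-4-(2,5-dimethoxyphenyl)-2-methylbut-2-en-1-yl]labd-7-ene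
Product: 23 (12R,13R)-15-[(2E)-4-(2,5-dimethoxyphenyl)-2-methylbut-2-en-1-yl]labd-7-en-12-ol
Conditions: TBAF, THF, rt → 50 °C
Reagents that add atoms: none
Why: Fluoride-mediated desilylation frees the C12 hydroxyl without affecting the alkenes or the aryl methyl ethers.

Step 17
Reactants: 23 (12R,13R)-15-[(2E)-4-(2,5-dimethoxyphenyl)-2-methylbut-2-en-1-yl]labd-7-en-12-ol
Product: 24 (12R,13R)-15-[(2E)-4-(2,5-dimethoxyphenyl)-2-methylbut-2-en-1-yl]labd-7-en-12-yl hydrogen sulfate
Conditions: SO3·pyridine, pyridine, 40 °C; aq. NaHCO3 work-up (sodium salt)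
Reagents that add atoms: sulfur trioxide–pyridine complex [O-]S(=O)(=O)[n+]1ccccc1
Why: O-sulfation with the sulfur trioxide–pyridine complex should convert the only free hydroxyl into the sulfate monoester with retention at C12, the hydroquinone oxygens being masked as methyl ethers.

Step 18
Reactants: 24 (12R,13R)-15-[(2E)-4-(2,5-dimethoxyphenyl)-2-methylbut-2-en-1-yl]labd-7-en-12-yl hydrogen sulfate
Product: 25 (12R,13R)-15-[(2E)-4-(3,6-dioxocyclohexa-1,4-dien-1-yl)-2-methylbut-2-en-1-yl]labd-7-en-12-yl hydrogen sulfate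
Conditions: (NH4)2Ce(NO3)6 (2.5 equiv), MeCN/H2O, 0 °C, short reaction time
Reagents that add atoms: water O
Why: Ceric ammonium nitrate oxidative demethylation of a 1,4-dimethoxyarene (one-electron oxidation, ipso addition of water, loss of methanol) should give the benzoquinone fast enough at 0 °C to spare the isolated alkenes and the sulfate salt.

Step 19
Reactants: 25 (12R,13R)-15-[(2E)-4-(3,6-dioxocyclohexa-1,4-dien-1-yl)-2-methylbut-2-en-1-yl]labd-7-en-12-yl hydrogen sulfate
Product: 26 target
Conditions: Na2S2O4, THF/H2O (degassed), rt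
Reagents that add atoms: none
Why: Dithionite reduces the quinone to the hydroquinone under near-neutral aqueous conditions that leave the sulfate ester and both alkenes untouched.

**Compound list**
1 | sclareol, (13R)-labd-14-ene-8α,13-diol | C[C@@]1(O)CC[C@H]2C(C)(C)CCC[C@]2(C)[C@H]1CC[C@@](C)(O)C=C | starting material
2 | sclareol diacetate, (13R)-labd-14-ene-8α,13-diyl diacetate | C[C@@]1(OC(C)=O)CC[C@H]2C(C)(C)CCC[C@]2(C)[C@H]1CC[C@@](C)(OC(C)=O)C=C | intermediate
3 | (13E)-labd-13-ene-8α,15-diyl diacetate | C[C@@]1(OC(C)=O)CC[C@H]2C(C)(C)CCC[C@]2(C)[C@H]1CC/C(C)=C/COC(C)=O | intermediate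
4 | (13E)-labd-13-ene-8α,15-diol | C[C@@]1(O)CC[C@H]2C(C)(C)CCC[C@]2(C)[C@H]1CC/C(C)=C/CO | intermediate
5 | (13S)-labdane-8α,15-diol | C[C@@]1(O)CC[C@H]2C(C)(C)CCC[C@]2(C)[C@H]1CC[C@H](C)CCO | intermediate
6 | (13S)-8α-hydroxylabdan-15-yl pivalate | C[C@@]1(O)CC[C@H]2C(C)(C)CCC[C@]2(C)[C@H]1CC[C@H](C)CCOC(=O)C(C)(C)C | intermediate
7 | (13S)-8α-(iodooxy)labdan-15-yl pivalate, the C8 hypoiodite | C[C@@]1(OI)CC[C@H]2C(C)(C)CCC[C@]2(C)[C@H]1CC[C@H](C)CCOC(=O)C(C)(C)C | intermediate (not isolated)
8 | (13R)-8α-hydroxy-12-iodolabdan-15-yl pivalate, C12 configuration not defined | C[C@@]1(O)CC[C@H]2C(C)(C)CCC[C@]2(C)[C@H]1CC(I)[C@H](C)CCOC(=O)C(C)(C)C | intermediate (not isolated)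
9 | (12R,13R)-8α,12-epoxylabdan-15-yl pivalate | C[C@@]12CC[C@H]3C(C)(C)CCC[C@]3(C)[C@H]1C[C@@H](O2)[C@H](C)CCOC(=O)C(C)(C)C | intermediate
10 | (12R,13R)-12-acetoxylabd-7-en-15-yl pivalate | CC1=CC[C@H]2C(C)(C)CCC[C@]2(C)[C@H]1C[C@@H](OC(C)=O)[C@H](C)CCOC(=O)C(C)(C)C | intermediate
11 | (12R,13R)-12-hydroxylabd-7-en-15-yl pivalate | CC1=CC[C@H]2C(C)(C)CCC[C@]2(C)[C@H]1C[C@@H](O)[C@H](C)CCOC(=O)C(C)(C)C | intermediate
12 | (12R,13R)-12-(tert-butyldimethylsilyloxy)labd-7-en-15-yl pivalate | CC1=CC[C@H]2C(C)(C)CCC[C@]2(C)[C@H]1C[C@@H](O[Si](C)(C)C(C)(C)C)[C@H](C)CCOC(=O)C(C)(C)C | intermediate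
13 | (12R,13R)-12-(tert-butyldimethylsilyloxy)labd-7-en-15-ol | CC1=CC[C@H]2C(C)(C)CCC[C@]2(C)[C@H]1C[C@@H](O[Si](C)(C)C(C)(C)C)[C@H](C)CCO | intermediate
14 | (12R,13R)-15-bromo-12-(tert-butyldimethylsilyloxy)labd-7-ene | CC1=CC[C@H]2C(C)(C)CCC[C@]2(C)[C@H]1C[C@@H](O[Si](C)(C)C(C)(C)C)[C@H](C)CCBr | intermediate
15 | 1,4-dimethoxybenzene | COc1ccc(OC)cc1 | starting material
16 | prenyl bromide, 1-bromo-3-methylbut-2-ene | CC(C)=CCBr | starting material
17 | 2,5-dimethoxyphenyllithium | [Li]c1cc(OC)ccc1OC | intermediate (not isolated)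
18 | 1,4-dimethoxy-2-(3-methylbut-2-en-1-yl)benzene | COc1ccc(OC)c(CC=C(C)C)c1 | intermediate
19 | (2E)-4-(2,5-dimethoxyphenyl)-2-methylbut-2-en-1-ol | COc1ccc(OC)c(C/C=C(\C)CO)c1 | intermediate
20 | 2-[(2E)-4-chloro-3-methylbut-2-en-1-yl]-1,4-dimethoxybenzene | COc1ccc(OC)c(C/C=C(\C)CCl)c1 | intermediate
21 | [(12R,13R)-12-(tert-butyldimethylsilyloxy)labd-7-en-15-yl]magnesium bromide | CC1=CC[C@H]2C(C)(C)CCC[C@]2(C)[C@H]1C[C@@H](O[Si](C)(C)C(C)(C)C)[C@H](C)CC[Mg]Br | intermediate (not isolated)
22 | (12R,13R)-12-(tert-butyldimethylsilyloxy)-15-[(2E)-4-(2,5-dimethoxyphenyl)-2-methylbut-2-en-1-yl]labd-7-ene | CC1=CC[C@H]2C(C)(C)CCC[C@]2(C)[C@H]1C[C@@H](O[Si](C)(C)C(C)(C)C)[C@H](C)CCC/C(C)=C/Cc1cc(OC)ccc1OC | intermediate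
23 | (12R,13R)-15-[(2E)-4-(2,5-dimethoxyphenyl)-2-methylbut-2-en-1-yl]labd-7-en-12-ol | CC1=CC[C@H]2C(C)(C)CCC[C@]2(C)[C@H]1C[C@@H](O)[C@H](C)CCC/C(C)=C/Cc1cc(OC)ccc1OC | intermediate
24 | (12R,13R)-15-[(2E)-4-(2,5-dimethoxyphenyl)-2-methylbut-2-en-1-yl]labd-7-en-12-yl hydrogen sulfate | CC1=CC[C@H]2C(C)(C)CCC[C@]2(C)[C@H]1C[C@@H](OS(=O)(=O)O)[C@H](C)CCC/C(C)=C/Cc1cc(OC)ccc1OC | intermediate
25 | (12R,13R)-15-[(2E)-4-(3,6-dioxocyclohexa-1,4-dien-1-yl)-2-methylbut-2-en-1-yl]labd-7-en-12-yl hydrogen sulfate | CC1=CC[C@H]2C(C)(C)CCC[C@]2(C)[C@H]1C[C@@H](OS(=O)(=O)O)[C@H](C)CCC/C(C)=C/CC1=CC(=O)C=CC1=O | intermediate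
26 | (12R,13R)-15-[(2E)-4-(2,5-dihydroxyphenyl)-2-methylbut-2-en-1-yl]labd-7-en-12-yl hydrogen sulfate | CC1=CC[C@H]2C(C)(C)CCC[C@]2(C)[C@H]1C[C@@H](OS(=O)(=O)O)[C@H](C)CCC/C(C)=C/Cc1cc(O)ccc1O | target

**Step count**
Total: 19 steps. Longest linear sequence: 16 steps (steps 1–11 and 15–19); the aryl fragment takes steps 12–14.

**Steps most likely to fail**

Step 6 (key step). What may go wrong: β-scission of the C8–C9 bond of the tertiary alkoxyl radical (opening ring B), 1,6-hydrogen transfer from the tertiary C13–H (six-membered ether and loss of the C13 configuration), or poor facial control at C12 during ring closure. Fallback, from 1 back to 9: the C12–O bond and both side-chain stereocentres are made by reagent-controlled crotylation instead of C–H functionalisation.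
- Sclareol 1 is degraded oxidatively (RuCl3 cat., NaIO4; then KOH and acidic lactonisation) to (+)-sclareolide F1.
- DIBAL-H at −78 °C gives the lactol 8α,12-epoxy-13,14,15,16-tetranorlabdan-12-ol F2.
- The open hydroxy-aldehyde form of the lactol is crotylated with (Z)-crotyldiisopinocampheylborane to (12R,13R)-labd-14-ene-8α,12-diol F3. The pinene antipode is chosen for attack giving 12R, and the Z geometry gives the 12,13-syn relationship.
- Acid-catalysed cyclodehydration through the C8 cation (cat. p-TsOH, MeNO2) closes the tetrahydrofuran with retention at C12 to (12R,13R)-8α,12-epoxylabd-14-ene F4.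
- 9-BBN hydroboration and oxidation of the vinyl group gives (12R,13R)-8α,12-epoxylabdan-15-ol F5, and pivaloylation (PivCl, pyridine) returns to 9.

Step 7. What may go wrong: non-regioselective proton loss from the C8 cation (exocyclic C8=C17 or tetrasubstituted C8=C9 alkene) and acid-induced hydride or methyl shifts on prolonged exposure. Fallback, from 9 back to 10: elimination and alkene placement are separated.
- The acetolysis is run under kinetic conditions (Ac2O, cat. TMSOTf, −40 °C, short time) and the alkene mixture is not equilibrated by acid. It is expected to contain the exocyclic isomer (12R,13R)-12-acetoxylabd-8(17)-en-15-yl pivalate F6 together with 10.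
- The unseparated mixture is isomerised with RhCl3·3H2O (cat.) in EtOH at 70 °C. This metal-hydride addition–elimination moves the exocyclic alkene to the trisubstituted ring position, so that F6 converges on 10.

Step 18. What may go wrong: acid-promoted loss of the sulfate, hydration or cyclisation of the C7=C8 or side-chain alkene in the acidic oxidising medium, or over-oxidation at the benzylic/allylic C4′ position. Fallback, from 23 back to 25: the order of oxidation and sulfation is reversed so that the sulfate never meets cerium(IV).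
- Alcohol 23 is oxidised with CAN (MeCN/H2O, 0 °C) to (12R,13R)-15-[(2E)-4-(3,6-dioxocyclohexa-1,4-dien-1-yl)-2-methylbut-2-en-1-yl]labd-7-en-12-ol F7.
- F7 is sulfated with SO3·DMF in DMF (no nucleophilic amine present) to give 25, which is reduced as in step 19.

**Further compounds**
F1 | step 6 | (+)-sclareolide | C[C@@]12CC[C@H]3C(C)(C)CCC[C@]3(C)[C@H]1CC(=O)O2
F2 | step 6 | 8α,12-epoxy-13,14,15,16-tetranorlabdan-12-ol (lactol, anomer mixture) | C[C@@]12CC[C@H]3C(C)(C)CCC[C@]3(C)[C@H]1CC(O)O2
F3 | step 6 | (12R,13R)-labd-14-ene-8α,12-diol | C[C@@]1(O)CC[C@H]2C(C)(C)CCC[C@]2(C)[C@H]1C[C@@H](O)[C@H](C)C=C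
F4 | step 6 | (12R,13R)-8α,12-epoxylabd-14-ene | C[C@@]12CC[C@H]3C(C)(C)CCC[C@]3(C)[C@H]1C[C@@H](O2)[C@H](C)C=C
F5 | step 6 | (12R,13R)-8α,12-epoxylabdan-15-ol | C[C@@]12CC[C@H]3C(C)(C)CCC[C@]3(C)[C@H]1C[C@@H](O2)[C@H](C)CCO
F6 | step 7 | (12R,13R)-12-acetoxylabd-8(17)-en-15-yl pivalate | C=C1CC[C@H]2C(C)(C)CCC[C@]2(C)[C@H]1C[C@@H](OC(C)=O)[C@H](C)CCOC(=O)C(C)(C)C
F7 | step 18 | (12R,13R)-15-[(2E)-4-(3,6-dioxocyclohexa-1,4-dien-1-yl)-2-methylbut-2-en-1-yl]labd-7-en-12-ol | CC1=CC[C@H]2C(C)(C)CCC[C@]2(C)[C@H]1C[C@@H](O)[C@H](C)CCC/C(C)=C/CC1=CC(=O)C=CC1=O
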